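**Retrosynthetic overview**
1. Target 16 ⇐ open tigloyl triketone acid 15 ⇐ enol lactone 14: the pyranone is closed last, by oxa-Michael addition of a ring oxygen to the tigloyl group as in the presumed biosynthesis; that oxygen is released from the lactone in the same flask.
2. 14 ⇐ arene 12 + prenyl donor 13: dearomatising C-prenylation creates the quaternary centre.
3. 12 ⇐ tigloyl lactone 5 + aldehyde 10: reductive C-alkylation. The cyclobutane is taken intact from (−)-verbenone, because acid-induced closure of a lavandulyl cation gives six-membered rings in the flask.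
4. 5 ⇐ dihydrocoumarin 3 ⇐ phloroglucinol + cinnamaldehyde: neoflavonoid-type annulation sets the benzylic centre; its lactone later serves as the masked pyran oxygen.
5. Ring order: carbocycle and cyclobutane bought; δ-lactone (step 1, temporary); pyranone (step 8).

Assumption: the antipodes of the triazolium salt and the cinchona alkaloid are chosen to give 3 and 16, as the closest analogies predict; the sense of induction is checked on the first run and the mirror-image catalyst (quinidine for quinine) is used if needed. The Trost ligand enantiomer is chosen to favour 14, with the same first-run check. Carbonate 13 is treated as a purchased reagent.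

**Route**

Step 1
Reactants: 1 phloroglucinol (3 equiv); 2 (E)-cinnamaldehyde
Product: 3 (4S)-5,7-dihydroxy-4-phenyl-3,4-dihydro-2H-chromen-2-one
Conditions: chiral aminoindanol-derived N-mesityl triazolium chloride (10 mol%), DBU (20 mol%), 3,3',5,5'-tetra-tert-butyldiphenoquinone (1.1 equiv), THF, 25 °C
Reagents that add atoms: none
Why: Oxidative NHC catalysis turns the enal into a chiral α,β-unsaturated acyl azolium, which the enol-like carbon of phloroglucinol attacks (Michael/Coates–Claisen-type annulation, as known for 2-naphthols and cyclic 1,3-diones), and lactonisation onto the neighbouring OH releases the carbene with C-4 set as S by the catalyst; excess symmetrical 1 suppresses double annulation.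

Step 2
Reactants: 3 (4S)-5,7-dihydroxy-4-phenyl-3,4-dihydro-2H-chromen-2-one; 4 tigloyl chloride
Product: 5 (4S)-5,7-dihydroxy-8-[(2E)-2-methylbut-2-enoyl]-4-phenyl-3,4-dihydro-2H-chromen-2-one
Conditions: AlCl3 (3.5 equiv), PhNO2, 0 → 25 °C; ice/aq. HCl
Reagents that add atoms: none
Why: Friedel–Crafts acylation at C-8 (ortho to 7-OH, para to 5-OH, the site acylated in 5,7-dihydroxy-4-arylcoumarins) is run before any acid-labile alkene is present, and the non-enolisable C-4 centre is untouched.

Step 3
Reactants: 6 (1S,5S)-(−)-verbenone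
Product: 7 (1S,3R)-3-acetyl-2,2-dimethylcyclobutane-1-carboxylic acid
Conditions: RuCl3·xH2O (2 mol%), NaIO4 (4.2 equiv), CCl4/MeCN/H2O, 25 °C
Reagents that add atoms: sodium periodate [Na+].[O-]I(=O)(=O)=O; water O
Why: RuO4 oxidative cleavage of the enone C=C with loss of one carbon as CO2 (α-keto acid decarboxylation) gives the cis keto acid, both stereocentres coming unchanged from the pinane skeleton.

Step 4
Reactants: 7 (1S,3R)-3-acetyl-2,2-dimethylcyclobutane-1-carboxylic acid
Product: 8 (1S,3S)-2,2-dimethyl-3-(prop-1-en-2-yl)cyclobutane-1-carboxylic acid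
Conditions: Ph3PCH3Br (2.5 equiv), KOtBu (2.4 equiv), THF, 0 → 25 °C; then H3O+
Reagents that add atoms: methyltriphenylphosphonium bromide C[P+](c1ccccc1)(c1ccccc1)c1ccccc1.[Br-]
Why: Wittig methylenation of the methyl ketone while the acid is protected as its carboxylate, with the cis-1,3 arrangement (the more stable one) retained.

Step 5
Reactants: 8 (1S,3S)-2,2-dimethyl-3-(prop-1-en-2-yl)cyclobutane-1-carboxylic acid
Product: 10 (1S,3S)-2,2-dimethyl-3-(prop-1-en-2-yl)cyclobutane-1-carbaldehyde, via acyl imidazolide 9 (not isolated)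
Conditions: CDI (1.1 equiv), THF, 25 °C; then DIBAL-H (2.1 equiv), −78 °C; Rochelle salt
Reagents that add atoms: none
Why: One-pot activation and partial reduction, in which the acyl imidazolide gives a stable tetrahedral aluminate that collapses to the aldehyde only on work-up, a protocol that preserves α-stereocentres.

Step 6
Reactants: 5 (4S)-5,7-dihydroxy-8-[(2E)-2-methylbut-2-enoyl]-4-phenyl-3,4-dihydro-2H-chromen-2-one; 10 (1S,3S)-2,2-dimethyl-3-(prop-1-en-2-yl)cyclobutane-1-carbaldehyde
Product: 12 (4S)-6-{[(1R,3S)-2,2-dimethyl-3-(prop-1-en-2-yl)cyclobutyl]methyl}-5,7-dihydroxy-8-[(2E)-2-methylbut-2-enoyl]-4-phenyl-3,4-dihydro-2H-chromen-2-one, via o-quinone methide 11 (not isolated)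
Conditions: Hantzsch ester (1.5 equiv), (PhO)2P(O)OH (10 mol%), CH2Cl2, 35 °C
Reagents that add atoms: none
Why: Reductive C-alkylation (Knoevenagel-type condensation then transfer hydrogenation): acid-catalysed hydroxyalkylation of the only free, doubly OH-activated carbon C-6 and dehydration give the o-quinone methide, which the Hantzsch ester reduces by conjugate hydride transfer, while the amine-free conditions avoid enamine epimerisation of the aldehyde α-carbon and base-induced closure of the tigloyl group.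

Step 7
Reactants: 12 (4S)-6-{[(1R,3S)-2,2-dimethyl-3-(prop-1-en-2-yl)cyclobutyl]methyl}-5,7-dihydroxy-8-[(2E)-2-methylbut-2-enoyl]-4-phenyl-3,4-dihydro-2H-chromen-2-one; 13 tert-butyl (2-methylbut-3-en-2-yl) carbonate
Product: 14 (4S,6S)-6-{[(1R,3S)-2,2-dimethyl-3-(prop-1-en-2-yl)cyclobutyl]methyl}-7-hydroxy-8-[(2E)-2-methylbut-2-enoyl]-6-(3-methylbut-2-en-1-yl)-4-phenyl-3,4-dihydro-2H-chromene-2,5(6H)-dione
Conditions: Pd2(dba)3·CHCl3 (2.5 mol%), the matched enantiomer of the DACH-phenyl Trost ligand (7.5 mol%), CH2Cl2, 0 °C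
Reagents that add atoms: none
Why: Proposed new method: Pd-catalysed asymmetric allylic dearomatisation (Tsuji–Trost), in which the carbonate ionises to a π-(dimethylallyl)Pd complex plus tert-butoxide and the phenoxide of 12 attacks the unsubstituted allyl terminus through C-6 (the only ring carbon flanked by two free oxygens; branched attack would join two quaternary carbons), the new centre being set by attack anti to the pseudo-axial C-4 phenyl reinforced by the ligand pocket; the closest known reactions are the Pd/Trost-ligand allylic dearomatisation of 1,3-disubstituted 2-naphthols, linear asymmetric prenylation of oxindoles with this carbonate, and racemic Pd-catalysed dearomative allylation of acylphloroglucinols.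

Step 8
Reactants: 14 (4S,6S)-6-{[(1R,3S)-2,2-dimethyl-3-(prop-1-en-2-yl)cyclobutyl]methyl}-7-hydroxy-8-[(2E)-2-methylbut-2-enoyl]-6-(3-methylbut-2-en-1-yl)-4-phenyl-3,4-dihydro-2H-chromene-2,5(6H)-dione
Product: 16 (3S)-3-[(2R,3S,6R)-6-{[(1R,3S)-2,2-dimethyl-3-(prop-1-en-2-yl)cyclobutyl]methyl}-4-hydroxy-2,3-dimethyl-6-(3-methylbut-2-en-1-yl)-5,7-dioxo-3,5,6,7-tetrahydro-2H-chromen-8-yl]-3-phenylpropanoic acid, via ring-opened triketone acid 15 (not isolated)
Conditions: (−)-quinine (2.2 equiv), H2O (5 equiv), PhCl, 0 → 25 °C; then 10% aq. citric acid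
Reagents that add atoms: water O
Why: Proposed new method: quinine/water opens the vinylogous-anhydride lactone of 14 and so releases the former lactone oxygen as an oxyanion (ion-paired with quininium) beside the tigloyl β-carbon while the 7-OH stays hydrogen-bonded to the enone carbonyl and turns the C=C towards that oxygen, so 6-endo oxa-Michael addition closes the pyranone through the correct oxygen, with C-2 set R by the alkaloid and C-3 set by kinetic protonation trans to the 2-methyl; the closest known reaction is the quinine-catalysed intramolecular oxa-Michael addition of 7-hydroxy-8-tigloylcoumarins to (2R,3S)-cis-2,3-dimethylchromanones.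

**Compound list**
1 | phloroglucinol | Oc1cc(O)cc(O)c1 | starting material
2 | (E)-cinnamaldehyde | O=C/C=C/c1ccccc1 | starting material
3 | (4S)-5,7-dihydroxy-4-phenyl-3,4-dihydro-2H-chromen-2-one | O=C1C[C@@H](c2ccccc2)c2c(O)cc(O)cc2O1 | intermediate
4 | tigloyl chloride, (E)-2-methylbut-2-enoyl chloride | C/C=C(\C)C(=O)Cl | starting material
5 | (4S)-5,7-dihydroxy-8-[(2E)-2-methylbut-2-enoyl]-4-phenyl-3,4-dihydro-2H-chromen-2-one | C/C=C(\C)C(=O)c1c(O)cc(O)c2c1OC(=O)C[C@H]2c1ccccc1 | intermediate
6 | (1S,5S)-(−)-verbenone | CC1=CC(=O)[C@H]2C[C@@H]1C2(C)C | starting material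
7 | (1S,3R)-3-acetyl-2,2-dimethylcyclobutane-1-carboxylic acid (cis-pinononic acid) | CC(=O)[C@@H]1C[C@H](C(=O)O)C1(C)C | intermediate
8 | (1S,3S)-2,2-dimethyl-3-(prop-1-en-2-yl)cyclobutane-1-carboxylic acid (cis) | C=C(C)[C@@H]1C[C@H](C(=O)O)C1(C)C | intermediate
9 | 1-[(1S,3S)-2,2-dimethyl-3-(prop-1-en-2-yl)cyclobutane-1-carbonyl]imidazole | C=C(C)[C@@H]1C[C@H](C(=O)n2ccnc2)C1(C)C | intermediate
10 | (1S,3S)-2,2-dimethyl-3-(prop-1-en-2-yl)cyclobutane-1-carbaldehyde (cis) | C=C(C)[C@@H]1C[C@H](C=O)C1(C)C | intermediate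
11 | o-quinone methide: (4S)-6-{[(1R,3S)-2,2-dimethyl-3-(prop-1-en-2-yl)cyclobutyl]methylidene}-7-hydroxy-8-tigloyl-4-phenyl-3,4-dihydro-2H-chromene-2,5(6H)-dione | C/C=C(\C)C(=O)C1=C(O)C(=C[C@H]2C[C@@H](C(C)=C)C2(C)C)C(=O)C2=C1OC(=O)C[C@H]2c1ccccc1 | intermediate
12 | (4S)-6-{[(1R,3S)-2,2-dimethyl-3-(prop-1-en-2-yl)cyclobutyl]methyl}-5,7-dihydroxy-8-[(2E)-2-methylbut-2-enoyl]-4-phenyl-3,4-dihydro-2H-chromen-2-one | C/C=C(\C)C(=O)c1c(O)c(C[C@H]2C[C@@H](C(C)=C)C2(C)C)c(O)c2c1OC(=O)C[C@H]2c1ccccc1 | intermediate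
13 | tert-butyl (2-methylbut-3-en-2-yl) carbonate | C=CC(C)(C)OC(=O)OC(C)(C)C | starting material
14 | (4S,6S)-6-{[(1R,3S)-2,2-dimethyl-3-(prop-1-en-2-yl)cyclobutyl]methyl}-7-hydroxy-8-[(2E)-2-methylbut-2-enoyl]-6-(3-methylbut-2-en-1-yl)-4-phenyl-3,4-dihydro-2H-chromene-2,5(6H)-dione | C/C=C(\C)C(=O)C1=C(O)[C@](CC=C(C)C)(C[C@H]2C[C@@H](C(C)=C)C2(C)C)C(=O)C2=C1OC(=O)C[C@H]2c1ccccc1 | intermediate
15 | (3S)-3-[(3R)-3-{[(1R,3S)-2,2-dimethyl-3-(prop-1-en-2-yl)cyclobutyl]methyl}-2,4-dihydroxy-5-[(2E)-2-methylbut-2-enoyl]-3-(3-methylbut-2-en-1-yl)-6-oxocyclohexa-1,4-dien-1-yl]-3-phenylpropanoic acid | C/C=C(\C)C(=O)C1=C(O)[C@](CC=C(C)C)(C[C@H]2C[C@@H](C(C)=C)C2(C)C)C(O)=C([C@@H](CC(=O)O)c2ccccc2)C1=O | intermediate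
16 | (3S)-3-[(2R,3S,6R)-6-{[(1R,3S)-2,2-dimethyl-3-(prop-1-en-2-yl)cyclobutyl]methyl}-4-hydroxy-2,3-dimethyl-6-(3-methylbut-2-en-1-yl)-5,7-dioxo-3,5,6,7-tetrahydro-2H-chromen-8-yl]-3-phenylpropanoic acid (CNP0328119.1; cis-2,3-dimethyl, cis-cyclobutane) | C=C(C)[C@@H]1C[C@H](C[C@@]2(CC=C(C)C)C(=O)C3=C(O)[C@@H](C)[C@@H](C)OC3=C([C@@H](CC(=O)O)c3ccccc3)C2=O)C1(C)C | target

**Count**
Total steps: 8. Longest linear sequence: 6 steps (6 → 7 → 8 → 10 → 12 → 14 → 16; steps 3, 4, 5, 6, 7, 8).

**Three steps most likely to fail, with fallbacks**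

Step 8 (pyranone closure). The risks are closure through the 7-oxygen instead of the freed lactone oxygen, trans product, or low ee at C-2. The fallback uses a covalent template and sets out from 14. BF3·OEt2 and iPr2NEt in CH2Cl2 at 0 °C tie the only enolic OH and the tigloyl carbonyl of 14 into the difluoroboron chelate of 14 F1. This blocks the 7-oxygen, locks the enone C=C towards the lactone oxygen and activates it. Quinine and water then open the lactone, and the freed oxygen adds to give the difluoroboron chelate of the chromanone F2. Aqueous NaOAc in MeOH/THF removes boron and the route is rejoined at 16.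

Step 7 (dearomatising prenylation). The risks are O-alkylation, reverse-prenyl product, attack at another carbon, and poor face selectivity. The fallback replaces the ionic C–C bond formation by a sigmatropic one and sets out from 12. The non-chelated 5-OH is O-alkylated with 3-chloro-3-methylbut-1-yne (CuCl2 cat., DBU, MeCN, 0 °C) to give the 5-O-(1,1-dimethylpropargyl) ether F3. Lindlar semi-hydrogenation gives the 5-O-(1,1-dimethylallyl) ether F4. Aromatic Claisen rearrangement (toluene, 100 °C) can only deliver a normal prenyl group to the neighbouring C-6, and the route is rejoined at 14; the C-6 epimers are separated if the C-4 phenyl alone gives insufficient face control.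

Step 1 (NHC annulation). The risks are simple O-acylation to the aryl cinnamate, double annulation, or low ee with this new enol partner. The fallback uses iminium catalysis and sets out from 1 and 2. Diphenylprolinol trimethylsilyl ether (20 mol%) with PhCO2H in toluene at 0 °C effects Friedel–Crafts alkylation and hemiacetalisation to the lactol (4S)-4-phenyl-3,4-dihydro-2H-chromene-2,5,7-triol F5. Ag2CO3 on Celite (toluene, 80 °C) oxidises the lactol in the presence of the free phenols, and the route is rejoined at 3.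

**Further compounds**
F1 | step 8 | difluoroboron chelate of 14 (boron bridging the 7-oxygen and the tigloyl carbonyl oxygen) | C/C=C(\C)C3=[O+][B-](F)(F)OC4=C3C5=C(C(=O)[C@@]4(CC=C(C)C)C[C@H]6C[C@@H](C(C)=C)C6(C)C)[C@H](c6ccccc6)CC(=O)O5
F2 | step 8 | difluoroboron chelate of 16 (boron bridging the 5-oxygen and the 4-oxygen of the chromanone) | C=C(C)[C@@H]1C[C@H](C[C@@]2(CC=C(C)C)C4=[O+][B-](F)(F)OC([C@@H](C)[C@@H](C)O5)=C4C5=C([C@@H](CC(=O)O)c3ccccc3)C2=O)C1(C)C
F3 | step 7 | (4S)-6-{[(1R,3S)-2,2-dimethyl-3-(prop-1-en-2-yl)cyclobutyl]methyl}-7-hydroxy-5-[(2-methylbut-3-yn-2-yl)oxy]-8-[(2E)-2-methylbut-2-enoyl]-4-phenyl-3,4-dihydro-2H-chromen-2-one | C/C=C(\C)C(=O)c1c(O)c(C[C@H]2C[C@@H](C(C)=C)C2(C)C)c(OC(C)(C)C#C)c2c1OC(=O)C[C@H]2c1ccccc1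
F4 | step 7 | (4S)-6-{[(1R,3S)-2,2-dimethyl-3-(prop-1-en-2-yl)cyclobutyl]methyl}-7-hydroxy-5-[(2-methylbut-3-en-2-yl)oxy]-8-[(2E)-2-methylbut-2-enoyl]-4-phenyl-3,4-dihydro-2H-chromen-2-one | C/C=C(\C)C(=O)c1c(O)c(C[C@H]2C[C@@H](C(C)=C)C2(C)C)c(OC(C)(C)C=C)c2c1OC(=O)C[C@H]2c1ccccc1
F5 | step 1 | (4S)-4-phenyl-3,4-dihydro-2H-chromene-2,5,7-triol (lactol, anomer mixture) | OC1C[C@@H](c2ccccc2)c2c(O)cc(O)cc2O1
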